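Target is what this flask is run for: an electrophile meets a nucleophile with free base present, and you have two earlier runs from which to reckon flasks theta and beta.

| flask | electrophile | nucleophile | free base | remark | time |
|---|---|---|---|---|---|
| Saturday's | 15 mM | 0.80 equiv | 2 equiv | run made earlier |  |
| Monday's | 10 mM | 1.6 equiv | 2 equiv | run made earlier |  |
| theta | 10 mM | 0.800 equiv | 2.00 equiv |  | 10 d |
| beta | 10 mM | 0.800 equiv | 4.00 equiv |  | 10 d |

| run | time / d | electrophile / % | target / % |
|---|---|---|---|
| Saturday's | 0.500 | 52.0 | 42.5 |
| Saturday's | 0.833 | 41.0 | 51.5 |
| Saturday's | 1.67 | 24.6 | 58.5 |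
| Saturday's | 3.00 | 14.2 | 63.1 |
| Saturday's | 6.00 | 5.3 | 62.3 |
| Monday's | 1.25 | 10.1 | 81.7 |
| Monday's | 2.50 | 2.4 | 88.3 |
| Monday's | 4.00 | 0.7 | 93.0 |
| Monday's | 5.00 | 0 | 92.5 |
| Monday's | 6.00 | 0 | 88.9 |

(scatter of a reading: 1 percentage point)

- the analysis behind the earlier runs scatters by 1 percentage point, standard deviation

- part of the electrophile that has reacted at the end, theta
- part of the electrophile that has reacted at the end, beta
- what raising the equivalents of free base from its lowest to its highest value here does to the part of the electrophile that has reacted (changes below 5 percentage points count as none) (it falls / it rises / no change)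

Keep a ledger in fractions of the electrophile charged, as it stands in Saturday's run at 6.00 d. Entry one: 5.3 % is left. Entry two: 62.3 % is target. The books need a third entry of 32.4 %. In Saturday's run the nucleophile, the limiting reagent at 0.80 equiv, has at most 17.7 %, still counted in fractions of the electrophile charged, not showing as target. The third entry is twice that, so my reading is that each lost unit holds two electrophiles, target having taken up another one.

If each step pairs two molecules, then at fixed equivalents the fraction left depends on c_electrophile times time. Theta has Saturday's equivalents, so its end lies at 6.67 d of Saturday time, the time in Saturday's run with the same product of c_electrophile and time. Between 3.00 d and 6.00 d of Saturday's run the logarithm of the fraction left fell at a read 0.329 d⁻¹. Carried on, that leaves 4.26 % in theta, so 95.7 % has reacted. Free base has no entry in my ledger, so I give beta the same figure and expect no change.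

The forecast said 96.5 % for theta, 98.5 % for beta and no change, with the words “Either way conversion is near complete”. Both of its figures stand higher than mine.

The flasks give 94.5 % for theta, 94.4 % for beta and no change.

    electrophile + nucleophile → acid set free + target (k = 0.00356 L mol⁻¹ s⁻¹)
    nucleophile + acid set free ⇌ protonated nucleophile, settled at all times (K = 1680 L mol⁻¹)
    acid set free + free base ⇌ salt of the base (K = 20700 L mol⁻¹, k = 0.00417 L mol⁻¹ s⁻¹)
    electrophile + target → side product (k = 1.81 × 10⁻⁴ L mol⁻¹ s⁻¹)

Theta keeps 5.5 % against the reckoned 4.26 %. Beta's answer moves by 5 percentage points at 0.714 equiv or 0.976 equiv of nucleophile, the other charges and the time held. Now take the neighbouring flask with 40 mM of electrophile, its equivalents and time as in theta. Its Saturday time is 26.7 d, so the same decline leaves 0.00597 %. That flask keeps more than reckoned, 0.12 %, with 99.9 % reacted and target at 58.3 %.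

The earlier runs and the new flask are calculated with constants of no real substance; the scatter is artificial.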